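**Strategy**

The route rests on cutting the unbranched henicosyl chain at its C5′–C6′ CH2–CH2 bond (numbered from pyrrole C5) and forming that bond by a crossed Kolbe electrolysis. Anodic decarboxylation of heptadecanoic acid and of 6-(5-formyl-1H-pyrrol-2-yl)hexanoic acid gives two primary alkyl radicals that pair at the electrode, so one operation completes the C21 chain with aldehyde and N–H unprotected. The step exploits the chain itself: no branch, heteroatom or stereocentre lies near the bond, and a five-methylene spacer keeps the radical site remote from the 2-formylpyrrole ring. The pyrrole acid, which carries a carboxyl group absent from the target, comes in two steps from pyrrole-2-carbaldehyde by C5–H alkylation and saponification.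

Key step: step 3

Remark: the target has no stereocentre and no stereogenic double bond, so it is achiral and no step has to control configuration.

**Route**

Step 1
Reactants: 1 1H-pyrrole-2-carbaldehyde; 2 ethyl 6-bromohexanoate
Product: 3 ethyl 6-(5-formyl-1H-pyrrol-2-yl)hexanoate
Conditions: 2 (2 equiv), PdCl2(MeCN)2 (10 mol %), norbornene (2 equiv), KHCO3 (3 equiv), DMA, 90 °C, air
Reagents that add atoms: none
Why: Catellani-type Pd(II)/norbornene C–H alkylation of an electron-poor NH-pyrrole (N-palladation, aminopalladation of norbornene, palladacycle formation at the only free carbon next to nitrogen, oxidative addition of the primary bromide, C–C reductive elimination, norbornene extrusion) should alkylate C5 selectively because the formyl group occupies the other α-position.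

Step 2
Reactants: 3 ethyl 6-(5-formyl-1H-pyrrol-2-yl)hexanoate
Product: 5 6-(5-formyl-1H-pyrrol-2-yl)hexanoic acid, via lithium 6-(5-formyl-1H-pyrrol-2-yl)hexanoate 4 (not isolated)
Conditions: LiOH·H2O (3 equiv), THF/MeOH/H2O, rt; then 1 M HCl to pH 3
Reagents that add atoms: lithium hydroxide, [Li+].[OH-]
Why: Saponification of the ethyl ester by hydroxide (BAc2 ester hydrolysis) should proceed cleanly because the non-enolisable, vinylogous-formamide aldehyde of the pyrrole is inert to cold aqueous base, and acidification releases the free acid.

Step 3
Reactants: 5 6-(5-formyl-1H-pyrrol-2-yl)hexanoic acid; 6 heptadecanoic acid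
Product: 9 5-henicosyl-1H-pyrrole-2-carbaldehyde, via hexadecyl radical 7 (not isolated), via 5-(5-formyl-1H-pyrrol-2-yl)pentyl radical 8 (not isolated)
Conditions: 6 (6 equiv), KOH (0.1 equiv per acid group), MeOH, 45–50 °C, undivided cell, Pt anode/Pt cathode, constant current ca. 0.2 A cm⁻², polarity reversed periodically
Reagents that add atoms: none
Why: Crossed Kolbe electrolysis: both carboxylates are oxidised at the platinum anode and lose CO2 to give the primary radicals 7 and 8, which combine in the dense radical layer at the electrode to form the C5′–C6′ CH2–CH2 bond, while protons are reduced to H2 at the cathode. The closest known reaction type is the crossed Kolbe coupling of a fatty acid with an ω-functionalised alkanoic acid such as a half ester or a keto acid. No ring is closed and no stereocentre is formed. The step needs hetero- over homo-coupling and radical pairing over oxidation of the pyrrole: the sixfold excess of cheap 6 should make nearly every radical 8 meet a radical 7, and the non-polar hydrocarbon formed from 6 alone separates easily from the polar aldehyde. The carboxylate layer that occupies the anode at high current density and the 2-formyl group, which turns the pyrrole into a vinylogous formamide of raised oxidation potential, should protect the ring. The five-methylene spacer and the fast pairing of unbranched primary radicals should outrun 1,5-hydrogen transfer, addition to the heteroarene and the cationic Hofer–Moest pathway.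

**Compound list**

1 | 1H-pyrrole-2-carbaldehyde | O=Cc1ccc[nH]1 | starting material
2 | ethyl 6-bromohexanoate | CCOC(=O)CCCCCBr | starting material
3 | ethyl 6-(5-formyl-1H-pyrrol-2-yl)hexanoate | CCOC(=O)CCCCCc1ccc(C=O)[nH]1 | intermediate
4 | lithium 6-(5-formyl-1H-pyrrol-2-yl)hexanoate | [Li+].[O-]C(=O)CCCCCc1ccc(C=O)[nH]1 | intermediate (not isolated)
5 | 6-(5-formyl-1H-pyrrol-2-yl)hexanoic acid | OC(=O)CCCCCc1ccc(C=O)[nH]1 | intermediate
6 | heptadecanoic acid | CCCCCCCCCCCCCCCCC(=O)O | starting material
7 | hexadecyl radical | CCCCCCCCCCCCCCC[CH2] | intermediate (not isolated)
8 | 5-(5-formyl-1H-pyrrol-2-yl)pentyl radical | [CH2]CCCCc1ccc(C=O)[nH]1 | intermediate (not isolated)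
9 | 5-henicosyl-1H-pyrrole-2-carbaldehyde | CCCCCCCCCCCCCCCCCCCCCc1ccc(C=O)[nH]1 | target

**Step count and risks**

Total step count: 3. Longest linear sequence: 3 steps (1 → 3 → 5 → 9).

Steps most likely to fail:

Step 3 (key step). Anodic oxidation of the pyrrole ring may compete with carboxylate oxidation, the paraffinic products may deposit on the anode and passivate it, and statistical pairing may divert the pyrrole radical into its own dimer. The fallback forms the same C5′–C6′ bond as an alkene by metathesis and sets out from 1. The C5–H alkylation conditions of step 1, applied to 1 with 6-bromohex-1-ene (C=CCCCCBr), should give 5-(hex-5-en-1-yl)-1H-pyrrole-2-carbaldehyde F1. Cross-metathesis of F1 with excess heptadec-1-ene (C=CCCCCCCCCCCCCCCC) using a second-generation Grubbs catalyst in CH2Cl2 at 40 °C should give 5-[(5E)-henicos-5-en-1-yl]-1H-pyrrole-2-carbaldehyde F2; the alkene geometry is irrelevant. Hydrogenation of F2 (H2, 1 atm, Pd/C, EtOAc, rt, stopped after one equivalent) should saturate the chain and come back to the route at 9.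

Step 1. Oxidative addition of the primary bromide to the palladacycle may be slow with the formyl-deactivated pyrrole, so that N-alkylation or β-hydride elimination of the alkyl–palladium species takes over. The fallback replaces C–H activation by cross-coupling of a pre-halogenated pyrrole and sets out from 2. Zinc insertion into 2 (Zn dust, catalytic I2, DMA, 80 °C) should give (6-ethoxy-6-oxohexyl)zinc bromide F3. Negishi coupling of F3, added slowly, with commercial 5-bromo-1H-pyrrole-2-carbaldehyde (O=Cc1ccc(Br)[nH]1) under Pd(OAc)2/SPhos in THF at rt should tolerate the aldehyde and the N–H and come back to the route at 3.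

Step 2. The deprotonated formylpyrrole may degrade in aqueous base by air oxidation or condensation during a slow hydrolysis. The fallback avoids base by using an acid-labile ester and sets out from 1. The C5–H alkylation conditions of step 1 with tert-butyl 6-bromohexanoate (CC(C)(C)OC(=O)CCCCCBr) should give tert-butyl 6-(5-formyl-1H-pyrrol-2-yl)hexanoate F4. Acidolysis of F4 with TFA in CH2Cl2 (0 °C to rt), to which the acid-stable 2-formylpyrrole should be inert, comes back to the route at 5.

**Further compounds**

F1 | step 3 | 5-(hex-5-en-1-yl)-1H-pyrrole-2-carbaldehyde | C=CCCCCc1ccc(C=O)[nH]1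
F2 | step 3 | 5-[(5E)-henicos-5-en-1-yl]-1H-pyrrole-2-carbaldehyde | CCCCCCCCCCCCCCC/C=C/CCCCc1ccc(C=O)[nH]1
F3 | step 1 | (6-ethoxy-6-oxohexyl)zinc bromide | CCOC(=O)CCCCC[Zn]Br
F4 | step 2 | tert-butyl 6-(5-formyl-1H-pyrrol-2-yl)hexanoate | CC(C)(C)OC(=O)CCCCCc1ccc(C=O)[nH]1
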